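**Plan**

Ring numbering used below: C1 carries the triene, C2 is CHMe, C3 CMe(OH), C4 CH(OAc), C5 CMe(OH), C6 CH(OAc). Enabling feature: the C1 alkenyl and C2 methyl are cis, all four oxygens (C3–C6) lie on the other face, and C3/C5 carry methyls; this is the imprint of a 3,5-dimethylcyclohexa-2,4-diene (C3=C4–C5=C6) closed between C1 and C2 and then oxygenated on its free face.
Retrosynthetic cuts, in order: the two acetates and two temporary acetonides; the pyrone–C(Me)=CH bond (aldol condensation of lithiated 6-ethylpyrone) and two Wittig C=C bonds of the side chain; the C4–O/C5–O bonds (hydroxyl-directed osmylation) and the C3–O/C6–O bonds (singlet oxygen [4+2]); the ring bond C1–C2 (6π electrocyclization of an acyclic trienoyl imide); the triene C=C bonds (Still–Gennari and Horner–Wadsworth–Emmons from tiglic aldehyde).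
Forward: the pyrone ring is made first (steps 1–3), the acyclic triene is assembled (steps 4–8), the carbocycle is closed last in one pericyclic event (step 9), then oxygenation (10–12), chain growth (13–16), union with the pyrone (17), unmasking and acetylation (18–19).
Stereochemistry: C1/C2 cis from disrotatory closure of the E,Z,E-triene, absolute sense from the MgBr2 chelate of the (R)-4-benzyloxazolidinone imide; C3/C6 from singlet oxygen anti to the C1/C2 groups; C4/C5 from osmylation directed syn by the new hydroxyls; alkene geometries from Still–Gennari (Z), HWE/Wittig (E) and E1cB elimination (E).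

Key step: step 9

Assumption: the configuration is taken exactly as drawn in the given SMILES, and compounds 1, 2, 7, 8, 10, 11, 25 and 27 are taken as purchasable.

**Route**

Step 1
Reactants: 1 ethyl 2-methyl-3-oxopentanoate; 2 N-methoxy-N-methylpropanamide
Product: 4 ethyl 2,4-dimethyl-3,5-dioxoheptanoate, via keto ester dianion 3 (not isolated)
Conditions: NaH, THF, 0 °C; n-BuLi, 0 °C; then 2, 0 °C to rt; aq. HCl
Reagents that add atoms: none
Why: The dianion of a β-keto ester is acylated at its more nucleophilic γ-carbon (dianion C-acylation of Claisen type), and the chelated tetrahedral adduct of the N-methoxy-N-methylamide should stop the reaction at the 3,5-diketo ester.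

Step 2
Reactants: 4 ethyl 2,4-dimethyl-3,5-dioxoheptanoate
Product: 5 6-ethyl-4-hydroxy-3,5-dimethyl-2H-pyran-2-one
Conditions: DBU, toluene, 110 °C; aq. HCl
Reagents that add atoms: none
Why: Base-mediated enol lactonization of a 3,5-diketo ester (triketide cyclization) should give the 4-hydroxy-2-pyrone with loss of ethanol, the pyrone being the thermodynamic sink.

Step 3
Reactants: 5 6-ethyl-4-hydroxy-3,5-dimethyl-2H-pyran-2-one
Product: 6 2-ethyl-6-methoxy-3,5-dimethyl-4H-pyran-4-one
Conditions: MeOTf, CH2Cl2, rt; aq. NaHCO3
Reagents that add atoms: methyl trifluoromethanesulfonate, COS(=O)(=O)C(F)(F)F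
Why: O-Methylation with the hard electrophile MeOTf should take place at the lactone carbonyl oxygen, the most basic site of the 4-hydroxy-2-pyrone, so that loss of the proton leaves the 2-methoxy-4-pyranone (regioselective O-alkylation).

Step 4
Reactants: 7 (R)-4-benzyloxazolidin-2-one; 8 2-(diethoxyphosphoryl)acetic acid
Product: 9 (R)-4-benzyl-3-[2-(diethoxyphosphoryl)acetyl]oxazolidin-2-one
Conditions: DCC, DMAP (cat.), CH2Cl2, 0 °C to rt
Reagents that add atoms: none
Why: Carbodiimide-mediated N-acylation of the oxazolidinone (DCC/DMAP coupling) should give the imide phosphonate without touching the stereocenter of the auxiliary.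

Step 5
Reactants: 10 (E)-2-methylbut-2-enal (tiglic aldehyde); 11 ethyl 2-[bis(2,2,2-trifluoroethoxy)phosphoryl]propanoate
Product: 13 ethyl (2Z,4E)-2,4-dimethylhexa-2,4-dienoate, via phosphonate carbanion 12 (not isolated)
Conditions: 11, KN(SiMe3)2, 18-crown-6, THF, −78 °C; then 10
Reagents that add atoms: none
Why: Still–Gennari olefination: the electron-poor trifluoroethyl phosphonate with a crown-ether-separated potassium counter-ion eliminates from the kinetic adduct and should give the (Z)-trisubstituted enoate while the E-alkene of tiglic aldehyde is untouched.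

Step 6
Reactants: 13 ethyl (2Z,4E)-2,4-dimethylhexa-2,4-dienoate
Product: 14 (2Z,4E)-2,4-dimethylhexa-2,4-dien-1-ol
Conditions: i-Bu2AlH, CH2Cl2, −78 °C; aq. potassium sodium tartrate
Reagents that add atoms: none
Why: i-Bu2AlH reduces the conjugated ester by 1,2-hydride delivery to the allylic alcohol (ester reduction) without affecting either alkene geometry.

Step 7
Reactants: 14 (2Z,4E)-2,4-dimethylhexa-2,4-dien-1-ol
Product: 15 (2Z,4E)-2,4-dimethylhexa-2,4-dienal
Conditions: MnO2, CH2Cl2, rt
Reagents that add atoms: none
Why: MnO2 oxidizes allylic alcohols selectively under neutral heterogeneous conditions (allylic oxidation) and should leave the labile (2Z)-geometry intact.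

Step 8
Reactants: 15 (2Z,4E)-2,4-dimethylhexa-2,4-dienal; 9 (R)-4-benzyl-3-[2-(diethoxyphosphoryl)acetyl]oxazolidin-2-one
Product: 16 (R)-4-benzyl-3-[(2E,4Z,6E)-4,6-dimethylocta-2,4,6-trienoyl]oxazolidin-2-one
Conditions: LiCl, i-Pr2NEt, MeCN, 0 °C
Reagents that add atoms: none
Why: Horner–Wadsworth–Emmons olefination under Masamune–Roush conditions is mild enough for the (Z)-enal and should give the (E)-enoyl imide, and at 0 °C the new triene should not yet cyclize.

Step 9
Reactants: 16 (R)-4-benzyl-3-[(2E,4Z,6E)-4,6-dimethylocta-2,4,6-trienoyl]oxazolidin-2-one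
Product: 17 (R)-4-benzyl-3-[(1S,6S)-3,5,6-trimethylcyclohexa-2,4-diene-1-carbonyl]oxazolidin-2-one
Conditions: MgBr2·OEt2 (2 equiv), CH2Cl2, 0 to 25 °C; aq. NH4Cl
Reagents that add atoms: none
Why: Proposed new method: the closest known reaction types are the thermal disrotatory 6π electrocyclization of (E,Z,E)-hexatrienes, its Lewis-acid-accelerated variant with acyl-substituted trienes, and the Diels–Alder reaction of metal-chelated enoyl oxazolidinones; here they are combined by running the electrocyclization on the MgBr2 chelate of the trienoyl imide so that the auxiliary decides the sense of the helical transition state. The six-membered carbocycle closes in one pericyclic event (6π, disrotatory) that forms the C1–C2 σ bond between the two triene termini and leaves the C3=C4–C5=C6 diene. Because both termini carry their substituents outside (2E and 6E), disrotation must place the C1 acyl group and the C2 methyl group cis, so the relative configuration is controlled by orbital symmetry and alkene geometry. The absolute configuration is controlled by the auxiliary: in the bidentate chelate the two carbonyls are syn and the enoyl unit s-cis, the benzyl group of the (R)-oxazolidinone covers the Cα-si face of C1 exactly where the incoming C2 terminus and its methyl group would have to pass, so the bond should form on the Cα-re face and give the (1S,6S) diene. The step needs torquoselectivity and stereospecificity: the first is secured by the rigid chelate (excess MgBr2 keeps unbound imide out and the temperature stays below that of the uncatalysed closure), the second by the absence of competing hydrogen shifts (the C2 methyl is outside, so no Z-alkyl C–H can reach a terminus) and by conditions too mild to isomerize the Z-alkene.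

Step 10
Reactants: 17 (R)-4-benzyl-3-[(1S,6S)-3,5,6-trimethylcyclohexa-2,4-diene-1-carbonyl]oxazolidin-2-one
Product: 19 enediol imide (C3–OH and C6–OH cis to each other and trans to the C1 acyl and C2 methyl; C4=C5 alkene), via endoperoxide 18 (not isolated)
Conditions: O2, tetraphenylporphyrin (cat.), visible light, CH2Cl2, −78 °C; then Zn, AcOH, 0 °C to rt
Reagents that add atoms: dioxygen, O=O
Why: Singlet oxygen adds in a [4+2] cycloaddition to the s-cis ring diene from the face opposite the cis C1 acyl and C2 methyl groups, which sets C3 and C6, and zinc in acetic acid cleaves only the O–O bond to give the cis-1,4-diol with retention at both carbons.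

Step 11
Reactants: 19 enediol imide
Product: 21 tetraol imide (hydroxyls at C3–C6 all cis and trans to the C1 acyl and C2 methyl), via osmate ester 20 (not isolated)
Conditions: OsO4 (1.05 equiv), TMEDA (1.1 equiv), CH2Cl2, −78 °C; then conc. HCl, MeOH, rt
Reagents that add atoms: osmium tetroxide, O=[Os](=O)(=O)=O
Why: Hydroxyl-directed dihydroxylation: the OsO4·TMEDA complex is hydrogen-bonded by the two allylic hydroxyls on the oxygenated face and should add syn to them across C4=C5, which sets C4 and C5 and makes all four oxygens cis; acid methanolysis then frees the diol from the hexavalent osmium ester.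

Step 12
Reactants: 21 tetraol imide
Product: 22 bis-acetonide imide (dioxolanes across C3/C4 and C5/C6)
Conditions: 2,2-dimethoxypropane, camphorsulfonic acid (cat.), acetone, rt
Reagents that add atoms: 2,2-dimethoxypropane, COC(C)(C)OC
Why: Acid-catalysed transketalization (acetonide formation) should tie the two cis-1,2-diol pairs C3/C4 and C5/C6 into two dioxolanes, the only way to protect all four hydroxyls.

Step 13
Reactants: 22 bis-acetonide imide
Product: 23 bis-acetonide primary alcohol (C1–CH2OH)
Conditions: LiBH4, MeOH (1 equiv), THF, 0 °C; aq. NaOH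
Reagents that add atoms: none
Why: LiBH4 attacks the exocyclic imide carbonyl (reductive removal of the oxazolidinone auxiliary) and should give the primary alcohol and the recoverable auxiliary while the acetonides and the C1 stereocenter are untouched.

Step 14
Reactants: 23 bis-acetonide primary alcohol
Product: 24 bis-acetonide aldehyde (C1–CHO)
Conditions: Dess–Martin periodinane, pyridine, CH2Cl2, 0 °C to rt
Reagents that add atoms: none
Why: Dess–Martin oxidation under pyridine-buffered, non-basic conditions should give the α-branched aldehyde without epimerization at C1 or β-elimination of the C6 oxygen.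

Step 15
Reactants: 24 bis-acetonide aldehyde; 25 2-(triphenylphosphoranylidene)propanal
Product: 26 bis-acetonide (E)-enal (C1–CH=C(Me)–CHO)
Conditions: toluene, 80 °C
Reagents that add atoms: none
Why: Wittig olefination with the stabilized, non-basic formyl ylide should give the (E)-trisubstituted enal directly, the neutral conditions protecting the C1 stereocenter.

Step 16
Reactants: 26 bis-acetonide (E)-enal; 27 2-(triphenylphosphoranylidene)acetaldehyde
Product: 28 bis-acetonide (2E,4E)-dienal (C1–CH=C(Me)–CH=CH–CHO)
Conditions: 27 (1.1 equiv), toluene, 70 °C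
Reagents that add atoms: none
Why: Wittig two-carbon homologation with the formylmethylene ylide should give the (2E,4E)-dienal, the near-stoichiometric ylide and moderate temperature keeping the less hindered product from reacting a second time.

Step 17
Reactants: 6 2-ethyl-6-methoxy-3,5-dimethyl-4H-pyran-4-one; 28 bis-acetonide (2E,4E)-dienal
Product: 32 bis-acetonide of di-O-deacetylamaurone B (all-E triene pyrone), via lithiated pyrone 29 (not isolated), via lithium aldolate 30 (not isolated), via allylic mesylate 31 (not isolated)
Conditions: 6, LiN(SiMe3)2, THF, −78 °C; then 28, −78 °C; then MsCl, −78 to 0 °C; then DBU, rt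
Reagents that add atoms: none
Why: Vinylogous aldol addition of the lithiated 6-ethylpyrone to the dienal followed by mesylation and E1cB elimination through the pyrone-stabilized carbanion (aldol condensation) should give the fully conjugated triene with the new trisubstituted alkene E, the geometry that avoids strain between the pyrone 5-methyl group and the chain.

Step 18
Reactants: 32 bis-acetonide of di-O-deacetylamaurone B
Product: 33 di-O-deacetylamaurone B (tetraol)
Conditions: AcOH/H2O (4:1), 40 °C, dark
Reagents that add atoms: none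
Why: Mild aqueous acid hydrolysis of the two acetonides (acetal cleavage) should free the tetraol, the methoxypyrone and the triene being stable to dilute acetic acid in the dark.

Step 19
Reactants: 33 di-O-deacetylamaurone B
Product: 34 Amaurone B
Conditions: Ac2O, pyridine, DMAP (cat.), CH2Cl2, 0 °C to rt
Reagents that add atoms: acetic anhydride, CC(=O)OC(C)=O
Why: Acetylation with Ac2O/pyridine discriminates by steric hindrance (selective O-acylation), so the two secondary hydroxyls at C4 and C6 should be esterified while the tertiary hydroxyls at C3 and C5 stay free.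

**Compound list**

1 | ethyl 2-methyl-3-oxopentanoate | CCC(=O)C(C)C(=O)OCC | starting material
2 | N-methoxy-N-methylpropanamide | CCC(=O)N(C)OC | starting material
3 | sodium lithium dianion of 1 (not isolated) | C[CH-]C(=O)[C-](C)C(=O)OCC.[Na+].[Li+] | intermediate
4 | ethyl 2,4-dimethyl-3,5-dioxoheptanoate | CCC(=O)C(C)C(=O)C(C)C(=O)OCC | intermediate
5 | 6-ethyl-4-hydroxy-3,5-dimethyl-2H-pyran-2-one | CCC1=C(C)C(O)=C(C)C(=O)O1 | intermediate
6 | 2-ethyl-6-methoxy-3,5-dimethyl-4H-pyran-4-one | CCc1oc(OC)c(C)c(=O)c1C | intermediate
7 | (R)-4-benzyloxazolidin-2-one | O=C1OC[C@@H](Cc2ccccc2)N1 | starting material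
8 | 2-(diethoxyphosphoryl)acetic acid | CCOP(=O)(OCC)CC(=O)O | starting material
9 | (R)-4-benzyl-3-[2-(diethoxyphosphoryl)acetyl]oxazolidin-2-one | O=C1OC[C@@H](Cc2ccccc2)N1C(=O)CP(=O)(OCC)OCC | intermediate
10 | (E)-2-methylbut-2-enal (tiglic aldehyde) | C/C=C(\C)C=O | starting material
11 | ethyl 2-[bis(2,2,2-trifluoroethoxy)phosphoryl]propanoate | CCOC(=O)C(C)P(=O)(OCC(F)(F)F)OCC(F)(F)F | starting material
12 | potassium carbanion of 11 (not isolated) | CCOC(=O)[C-](C)P(=O)(OCC(F)(F)F)OCC(F)(F)F.[K+] | intermediate
13 | ethyl (2Z,4E)-2,4-dimethylhexa-2,4-dienoate | C/C=C(\C)/C=C(/C)C(=O)OCC | intermediate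
14 | (2Z,4E)-2,4-dimethylhexa-2,4-dien-1-ol | C/C=C(\C)/C=C(/C)CO | intermediate
15 | (2Z,4E)-2,4-dimethylhexa-2,4-dienal | C/C=C(\C)/C=C(/C)C=O | intermediate
16 | (R)-4-benzyl-3-[(2E,4Z,6E)-4,6-dimethylocta-2,4,6-trienoyl]oxazolidin-2-one | O=C1OC[C@@H](Cc2ccccc2)N1C(=O)/C=C/C(/C)=C\C(\C)=C\C | intermediate
17 | (R)-4-benzyl-3-[(1S,6S)-3,5,6-trimethylcyclohexa-2,4-diene-1-carbonyl]oxazolidin-2-one (C1 acyl and C2 methyl cis) | O=C1OC[C@@H](Cc2ccccc2)N1C(=O)[C@@H]1[C@H](C)C(C)=CC(C)=C1 | intermediate
18 | endoperoxide imide: O–O bridge from C3 to C6 on the face opposite the C1 acyl and C2 methyl (not isolated) | O=C1OC[C@@H](Cc2ccccc2)N1C(=O)[C@@H]1[C@H](C)[C@@]2(C)OO[C@@H]1C(C)=C2 | intermediate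
19 | enediol imide: C3–OH and C6–OH cis, trans to the C1 acyl and C2 methyl, C4=C5 alkene | O=C1OC[C@@H](Cc2ccccc2)N1C(=O)[C@@H]1[C@H](C)[C@@](C)(O)C=C(C)[C@H]1O | intermediate
20 | C4/C5 osmate ester of 19, hexavalent osmium, TMEDA-ligated (not isolated) | O=C1OC[C@@H](Cc2ccccc2)N1C(=O)[C@@H]1[C@H](C)[C@@](C)(O)[C@H]3O[Os](=O)(=O)O[C@@]3(C)[C@H]1O.CN(C)CCN(C)C | intermediate
21 | tetraol imide: C3–C6 hydroxyls all cis, trans to the C1 acyl and C2 methyl | O=C1OC[C@@H](Cc2ccccc2)N1C(=O)[C@@H]1[C@H](C)[C@@](C)(O)[C@@H](O)[C@@](C)(O)[C@H]1O | intermediate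
22 | bis-acetonide imide (C3/C4 and C5/C6 isopropylidene acetals) | O=C1OC[C@@H](Cc2ccccc2)N1C(=O)[C@@H]1[C@H](C)[C@@]3(C)OC(C)(C)O[C@H]3[C@@]4(C)OC(C)(C)O[C@@H]14 | intermediate
23 | bis-acetonide primary alcohol (C1–CH2OH) | OC[C@@H]1[C@H](C)[C@@]3(C)OC(C)(C)O[C@H]3[C@@]4(C)OC(C)(C)O[C@@H]14 | intermediate
24 | bis-acetonide aldehyde (C1–CHO) | O=C[C@@H]1[C@H](C)[C@@]3(C)OC(C)(C)O[C@H]3[C@@]4(C)OC(C)(C)O[C@@H]14 | intermediate
25 | 2-(triphenylphosphoranylidene)propanal | CC(C=O)=P(c1ccccc1)(c1ccccc1)c1ccccc1 | starting material
26 | bis-acetonide (E)-enal, C1–CH=C(Me)–CHO | O=C/C(C)=C/[C@@H]1[C@H](C)[C@@]3(C)OC(C)(C)O[C@H]3[C@@]4(C)OC(C)(C)O[C@@H]14 | intermediate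
27 | 2-(triphenylphosphoranylidene)acetaldehyde | O=CC=P(c1ccccc1)(c1ccccc1)c1ccccc1 | starting material
28 | bis-acetonide (2E,4E)-dienal, C1–CH=C(Me)–CH=CH–CHO | O=C/C=C/C(C)=C/[C@@H]1[C@H](C)[C@@]3(C)OC(C)(C)O[C@H]3[C@@]4(C)OC(C)(C)O[C@@H]14 | intermediate
29 | lithiated pyrone, lithium salt of 6 deprotonated at the ethyl CH2 (not isolated) | C[CH-]c1oc(OC)c(C)c(=O)c1C.[Li+] | intermediate
30 | lithium aldolate, mixture at the two new carbons (not isolated) | COc1oc(C(C)C([O-])/C=C/C(C)=C/[C@@H]2[C@H](C)[C@@]3(C)OC(C)(C)O[C@H]3[C@@]4(C)OC(C)(C)O[C@@H]24)c(C)c(=O)c1C.[Li+] | intermediate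
31 | allylic mesylate of the aldol adduct (not isolated) | COc1oc(C(C)C(OS(C)(=O)=O)/C=C/C(C)=C/[C@@H]2[C@H](C)[C@@]3(C)OC(C)(C)O[C@H]3[C@@]4(C)OC(C)(C)O[C@@H]24)c(C)c(=O)c1C | intermediate
32 | bis-acetonide of di-O-deacetylamaurone B (all-E triene) | COc1oc(/C(C)=C/C=C/C(C)=C/[C@@H]2[C@H](C)[C@@]3(C)OC(C)(C)O[C@H]3[C@@]4(C)OC(C)(C)O[C@@H]24)c(C)c(=O)c1C | intermediate
33 | di-O-deacetylamaurone B (tetraol) | COc1oc(/C(C)=C/C=C/C(C)=C/[C@@H]2[C@H](C)[C@@](C)(O)[C@@H](O)[C@@](C)(O)[C@H]2O)c(C)c(=O)c1C | intermediate
34 | Amaurone B | COc1oc(/C(C)=C/C=C/C(C)=C/[C@@H]2[C@H](C)[C@@](C)(O)[C@@H](OC(C)=O)[C@@](C)(O)[C@H]2OC(C)=O)c(C)c(=O)c1C | target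

**Count and risks**

Total step count: 19. Longest linear sequence: 15 steps (steps 5–19, from 10).

Steps most likely to fail:

1. Step 9 (proposed new method). What may go wrong: the two helical transition states are not differentiated well enough (poor torquoselectivity), or closure of the chelate is slower than the unselective closure of unbound imide. Fallback with known chemistry, setting out from 15 and returning at 17: Masamune–Roush olefination of 15 with allyl diethylphosphonoacetate should give allyl (2E,4Z,6E)-4,6-dimethylocta-2,4,6-trienoate F1. Heating in toluene at 80 °C should close it by the purely thermal disrotatory 6π electrocyclization to racemic allyl cis-3,5,6-trimethylcyclohexa-2,4-diene-1-carboxylate F2. Pd(PPh3)4 and morpholine should remove the allyl group under neutral conditions to give racemic cis-3,5,6-trimethylcyclohexa-2,4-diene-1-carboxylic acid F3. DCC/DMAP coupling with 7 should then give 17 together with the diastereomeric imide (R)-4-benzyl-3-[(1R,6R)-3,5,6-trimethylcyclohexa-2,4-diene-1-carbonyl]oxazolidin-2-one F4, from which 17 is separated by chromatography or crystallization, the auxiliary serving as a covalent resolving agent.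

2. Step 11. What may go wrong: loss of hydrogen-bond direction so that osmylation takes place on the face of the C1/C2 substituents, or no osmylation at the hindered trisubstituted alkene. Fallback setting out from 17 and returning at 21: photooxygenation as in step 10 but without the zinc quench gives isolated endoperoxide 18. In this bicyclo[2.2.2] frame the alkene face anti to the O–O bridge is blocked by the C1 acyl and C2 methyl groups, so catalytic OsO4 with N-methylmorpholine N-oxide in acetone/water should add syn to the peroxide bridge by steric control and give the diol endoperoxide F5. Zn/AcOH then cleaves the O–O bond to give 21.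

3. Step 17. What may go wrong: deprotonation of the dienal at C1–H instead of carbonyl addition, retro-aldol cleavage during mesylation, or elimination to a mixture of alkene isomers. Fallback setting out from 6 (with 28) and returning at 32: N-bromosuccinimide with AIBN should brominate the activated CH2 of the ethyl group to give 2-(1-bromoethyl)-6-methoxy-3,5-dimethyl-4H-pyran-4-one F6. Arbuzov reaction with P(OEt)3 at 120 °C should give diethyl [1-(6-methoxy-3,5-dimethyl-4-oxo-4H-pyran-2-yl)ethyl]phosphonate F7. Horner–Wadsworth–Emmons olefination of 28 with the sodium salt of this phosphonate (NaN(SiMe3)2, THF, −78 °C to rt) should form the pyrone–C(Me)=CH bond directly and give 32.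

**Further compounds**

F1 | step 9 | allyl (2E,4Z,6E)-4,6-dimethylocta-2,4,6-trienoate | C/C=C(\C)/C=C(/C)\C=C\C(=O)OCC=C
F2 | step 9 | racemic allyl cis-3,5,6-trimethylcyclohexa-2,4-diene-1-carboxylate (one enantiomer drawn) | C=CCOC(=O)[C@@H]1[C@H](C)C(C)=CC(C)=C1
F3 | step 9 | racemic cis-3,5,6-trimethylcyclohexa-2,4-diene-1-carboxylic acid (one enantiomer drawn) | OC(=O)[C@@H]1[C@H](C)C(C)=CC(C)=C1
F4 | step 9 | (R)-4-benzyl-3-[(1R,6R)-3,5,6-trimethylcyclohexa-2,4-diene-1-carbonyl]oxazolidin-2-one | O=C1OC[C@@H](Cc2ccccc2)N1C(=O)[C@H]1[C@@H](C)C(C)=CC(C)=C1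
F5 | step 11 | diol endoperoxide imide: C4–OH and C5–OH syn to the C3–C6 peroxide bridge | O=C1OC[C@@H](Cc2ccccc2)N1C(=O)[C@@H]1[C@H](C)[C@@]2(C)OO[C@@H]1[C@](C)(O)[C@@H]2O
F6 | step 17 | 2-(1-bromoethyl)-6-methoxy-3,5-dimethyl-4H-pyran-4-one | CC(Br)c1oc(OC)c(C)c(=O)c1C
F7 | step 17 | diethyl [1-(6-methoxy-3,5-dimethyl-4-oxo-4H-pyran-2-yl)ethyl]phosphonate | CCOP(=O)(OCC)C(C)c1oc(OC)c(C)c(=O)c1C
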